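**Plan**

- Retrosynthesis: hydrolyse the ester; cut C8–C9 (sp3–sp2) between the dioxane side arm and the alkylidene carbon; cut the O1–O2 bond of the 1,2-dioxane; cut C2–C3 (aldol); in the bicycle cut C1'–C2' (ring B) and C4'–C4a'.
- Enabling feature: O1–O2 joins the oxygen on C3 (a secondary syn-aldol carbinol) to the oxygen on C6 (a tertiary carbinol) across the four-carbon unit C3–C4–C5–C6, so the six-membered peroxide ring can be closed last between two C–O bonds that are already stereodefined.
- Forward, core: geraniol supplies C4–C8 with C6; an Evans aldol adds C1–C3; both hydroxyls are O-aminated and oxidation of the 3,6-bis(aminooxy) ester closes the 1,2-dioxane.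
- Forward, bicycle and union: ring A comes from 2,2-dimethylcyclohexanone; ring B is closed by a copper-catalysed borylative cyclisation that also fixes the Z-alkylidene; Negishi coupling joins the fragments and the ester is hydrolysed.
- Stereochemistry: C6 from Sharpless epoxidation (D-(−)-tartrate) and hydride opening; C2/C3 from the (S)-benzyloxazolidinone syn-aldol; alkene geometry from syn-borylcupration; the key step forms no stereocentre and breaks no C–O bond.

Key step: step 10

Remark: C1–C9 label the octanoate chain (C3 and C6 become the dioxane carbons) and primed numbers the octahydronaphthalene; 3,3-di-tert-butyloxaziridine is assumed to be made in one operation from commercial 2,2,4,4-tetramethylpentan-3-imine and mCPBA; the C8 silyl ether is triisopropylsilyl so that it does not migrate to the potassium alkoxides of step 8.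

**Route**

Step 1
Reactants: 1 geraniol
Product: 2 (2R,3R)-2,3-epoxygeraniol
Conditions: Ti(Oi-Pr)4 (cat.), D-(−)-diethyl tartrate (cat.), t-BuOOH, 4 Å MS, CH2Cl2, −20 °C
Reagents that add atoms: tert-butyl hydroperoxide, CC(C)(C)OO
Why: Sharpless asymmetric epoxidation of the allylic alcohol, in which the titanium D-(−)-tartrate complex delivers oxygen to the face that gives the (2R,3R)-epoxide (this sets the later C6 centre) and leaves the remote trisubstituted alkene untouched.

Step 2
Reactants: 2 (2R,3R)-2,3-epoxygeraniol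
Product: 3 (3R)-3,7-dimethyloct-6-ene-1,3-diol
Conditions: NaAlH2(OCH2CH2OMe)2, THF, 0 °C to rt
Reagents that add atoms: none
Why: Hydroxyl-directed reductive epoxide opening, the C1 alkoxyaluminate delivering hydride to C2 so that the 1,3-diol forms and the tertiary C–O bond (configuration retained) is not broken.

Step 3
Reactants: 3 (3R)-3,7-dimethyloct-6-ene-1,3-diol
Product: 4 (3R)-3,7-dimethyl-1-(triisopropylsilyloxy)oct-6-en-3-ol
Conditions: i-Pr3SiCl, imidazole, CH2Cl2, 0 °C to rt
Reagents that add atoms: chlorotriisopropylsilane, CC(C)[Si](Cl)(C(C)C)C(C)C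
Why: Silylation with a bulky chlorosilane is selective for the primary hydroxyl over the tertiary one.

Step 4
Reactants: 4 (3R)-3,7-dimethyl-1-(triisopropylsilyloxy)oct-6-en-3-ol
Product: 5 (3R)-3,7-dimethyl-3-(triethylsilyloxy)-1-(triisopropylsilyloxy)oct-6-ene
Conditions: Et3SiOTf, 2,6-lutidine, CH2Cl2, −78 to 0 °C
Reagents that add atoms: triethylsilyl triflate, CC[Si](CC)(CC)OS(=O)(=O)C(F)(F)F
Why: The silyl triflate silylates the hindered tertiary alcohol, which would otherwise close to a lactol with the aldehyde made in the next step.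

Step 5
Reactants: 5 (3R)-3,7-dimethyl-3-(triethylsilyloxy)-1-(triisopropylsilyloxy)oct-6-ene
Product: 7 (4R)-4-methyl-4-(triethylsilyloxy)-6-(triisopropylsilyloxy)hexanal, via ozonide 6 (not isolated)
Conditions: O3, CH2Cl2, −78 °C; then PPh3, −78 °C to rt
Reagents that add atoms: ozone, [O-][O+]=O
Why: Ozonolysis with reductive work-up cleaves the only alkene to the aldehyde and acetone, silyl ethers being inert.

Step 6
Reactants: 8 (4S)-4-benzyl-3-propanoyl-1,3-oxazolidin-2-one; 7 (4R)-4-methyl-4-(triethylsilyloxy)-6-(triisopropylsilyloxy)hexanal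
Product: 10 (4S)-4-benzyl-3-[(2S,3R,6R)-3-hydroxy-2,6-dimethyl-6-(triethylsilyloxy)-8-(triisopropylsilyloxy)octanoyl]-1,3-oxazolidin-2-one, via boron Z-enolate 9 (not isolated)
Conditions: Bu2BOTf, Et3N, CH2Cl2, −78 to 0 °C; then 7, −78 to 0 °C; pH 7 buffer, MeOH, H2O2
Reagents that add atoms: none
Why: Evans syn-aldol, the Z-boron enolate reacting through a chair (Zimmerman–Traxler) transition state in which the benzyl group of the (S)-auxiliary shields one enolate face, so that C2 (S) and C3 (R) are set together by the auxiliary and the remote C6 centre has no say.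

Step 7
Reactants: 10 Evans aldol adduct
Product: 12 (2S,3R,6R)-3,6-dihydroxy-2,6-dimethyl-8-(triisopropylsilyloxy)octanoic acid, via triethylsilyl-protected hydroxy acid 11 (not isolated)
Conditions: LiOH, H2O2, THF/H2O, 0 °C; Na2SO3; then 1 M HCl, THF, rt
Reagents that add atoms: hydrogen peroxide, OO
Why: Lithium hydroperoxide attacks the exocyclic imide carbonyl selectively (standard auxiliary cleavage, C2 untouched), and the dilute-acid stage hydrolyses the tertiary triethylsilyl ether while the primary triisopropylsilyl ether survives.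

Step 8
Reactants: 12 (2S,3R,6R)-3,6-dihydroxy-2,6-dimethyl-8-(triisopropylsilyloxy)octanoic acid
Product: 14 (2S,3R,6R)-3,6-bis(aminooxy)-2,6-dimethyl-8-(triisopropylsilyloxy)octanoic acid, via tripotassium salt 13 (not isolated)
Conditions: KH (3.3 equiv), THF/DMPU, 0 °C to rt; then 3,3-di-tert-butyloxaziridine (3 equiv), −40 °C to rt; AcOH
Reagents that add atoms: 3,3-di-tert-butyloxaziridine, CC(C)(C)C1(C(C)(C)C)NO1
Why: Electrophilic amination of alkoxides by an N–H oxaziridine transfers NH to oxygen without breaking either C–O bond, so C3 and C6 keep their configurations; it is run on the carboxylate because a β-alkoxide ester would undergo retro-aldol cleavage or cyclise to an isoxazolidinone, and the hindered ketone by-product cannot condense with the product.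

Step 9
Reactants: 14 (2S,3R,6R)-3,6-bis(aminooxy)-2,6-dimethyl-8-(triisopropylsilyloxy)octanoic acid
Product: 15 methyl (2S,3R,6R)-3,6-bis(aminooxy)-2,6-dimethyl-8-(triisopropylsilyloxy)octanoate
Conditions: Me3SiCHN2, toluene/MeOH, 0 °C
Reagents that add atoms: (trimethylsilyl)diazomethane, C[Si](C)(C)C=[N+]=[N-]
Why: Diazoalkane esterification methylates only the carboxylic acid under neutral conditions and leaves the weakly basic aminooxy groups alone; the ester should be oxidised at once, since a free β-aminooxy methyl ester can close slowly to an isoxazolidin-3-one.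

Step 10
Reactants: 15 methyl (2S,3R,6R)-3,6-bis(aminooxy)-2,6-dimethyl-8-(triisopropylsilyloxy)octanoate
Product: 17 methyl (2S)-2-[(3R,6R)-6-methyl-6-[2-(triisopropylsilyloxy)ethyl]-1,2-dioxan-3-yl]propanoate, via cyclic cis-hyponitrite 16 (not isolated)
Conditions: PhI(OAc)2 (2.2 equiv), CH2Cl2, high dilution (slow addition of 15), −40 °C to rt
Reagents that add atoms: none
Why: Proposed new method: each aminooxy nitrogen exchanges onto trivalent iodine and loses PhI to give an alkoxynitrene equivalent; N–N coupling and a second two-electron oxidation should give the eight-membered cis-hyponitrite 16, whose strained Z-azo unit should lose N2 well below room temperature and leave a singlet pair of alkoxyl radicals on C3 and C6. The closest known reactions are the oxidation of O-alkylhydroxylamines (Pb(OAc)4 or PhI(OAc)2) to dialkyl hyponitrites and the thermolysis of hyponitrites, where caged alkoxyl radical pairs give some dialkyl peroxide. The 1,2-dioxane closes by recombination of the two oxygen radicals (O–O bond formation, six-membered ring), the pair being held together by the C3–C4–C5–C6 tether. No stereocentre is formed, and because neither C–O bond is broken the configurations set in steps 1 and 6 are carried through with retention. The step needs intramolecular N–N coupling to beat oligomerisation (high dilution, slow addition) and O–O closure to beat 1,5-hydrogen transfer from C3–H and β-scission at C6; the singlet birth of the pair, the short tether, the low temperature and a solvent without easily abstracted hydrogen are meant to secure this.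

Step 11
Reactants: 17 dioxane silyl ether
Product: 18 methyl (2S)-2-[(3R,6R)-6-(2-hydroxyethyl)-6-methyl-1,2-dioxan-3-yl]propanoate
Conditions: Bu4NF, AcOH, THF, 0 °C to rt
Reagents that add atoms: none
Why: Fluoride desilylation buffered with acetic acid removes the silyl ether without exposing the β-peroxy ester to base, which could open the ring by retro-oxa-Michael elimination.

Step 12
Reactants: 18 methyl (2S)-2-[(3R,6R)-6-(2-hydroxyethyl)-6-methyl-1,2-dioxan-3-yl]propanoate
Product: 19 methyl (2S)-2-[(3R,6R)-6-(2-iodoethyl)-6-methyl-1,2-dioxan-3-yl]propanoate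
Conditions: I2, PPh3, imidazole, CH2Cl2, 0 °C
Reagents that add atoms: iodine, II
Why: Appel-type iodination replaces the primary hydroxyl by SN2 at C8; the phosphine is tied up as its iodine adduct before the alcohol is added, and dialkyl peroxides react only slowly with triarylphosphines.

Step 13
Reactants: 20 2,2-dimethylcyclohexanone
Product: 21 methyl 3,3-dimethyl-2-oxocyclohexane-1-carboxylate
Conditions: NaH, (MeO)2CO, THF, reflux; AcOH
Reagents that add atoms: dimethyl carbonate, COC(=O)OC
Why: Claisen-type C-acylation of the ketone enolate, which can form only at the single enolisable α-position.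

Step 14
Reactants: 21 methyl 3,3-dimethyl-2-oxocyclohexane-1-carboxylate
Product: 23 methyl 3,3-dimethyl-2-(trifluoromethylsulfonyloxy)cyclohex-1-ene-1-carboxylate, via sodium enolate 22 (not isolated)
Conditions: NaH, Et2O, 0 °C; then Tf2O, 0 °C
Reagents that add atoms: triflic anhydride, O=S(=O)(OS(=O)(=O)C(F)(F)F)C(F)(F)F
Why: O-sulfonylation of the β-keto ester enolate gives the tetrasubstituted enol triflate, its position fixed by the β-keto ester.

Step 15
Reactants: 24 (4-bromobut-1-yn-1-yl)trimethylsilane; 23 enol triflate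
Product: 26 methyl 3,3-dimethyl-2-[4-(trimethylsilyl)but-3-yn-1-yl]cyclohex-1-ene-1-carboxylate, via alkylzinc bromide 25 (not isolated)
Conditions: 24, Zn dust, LiCl, THF, 50 °C; then 23, PdCl2(dppf) (5 mol %), THF, 50 °C
Reagents that add atoms: none
Why: Negishi coupling of a primary alkylzinc halide with an electron-poor enol triflate forms C4'–C4a'; the dppf ligand suppresses β-hydride elimination and the silyl group masks the acidic alkyne C–H.

Step 16
Reactants: 26 coupled ester
Product: 27 {3,3-dimethyl-2-[4-(trimethylsilyl)but-3-yn-1-yl]cyclohex-1-en-1-yl}methanol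
Conditions: i-Bu2AlH, CH2Cl2, −78 °C; aq. KNaC4H4O6
Reagents that add atoms: none
Why: Hydride 1,2-reduction of the conjugated ester to the allylic alcohol at low temperature, where the silylalkyne is not hydroaluminated.

Step 17
Reactants: 27 silylalkyne allylic alcohol
Product: 28 [2-(but-3-yn-1-yl)-3,3-dimethylcyclohex-1-en-1-yl]methanol
Conditions: K2CO3 (cat.), MeOH, rt
Reagents that add atoms: none
Why: Base-catalysed methanolysis of the alkynyl C–Si bond frees the terminal alkyne.

Step 18
Reactants: 28 [2-(but-3-yn-1-yl)-3,3-dimethylcyclohex-1-en-1-yl]methanol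
Product: 29 [2-(but-3-yn-1-yl)-3,3-dimethylcyclohex-1-en-1-yl]methyl diethyl phosphate
Conditions: (EtO)2P(O)Cl, pyridine, DMAP (cat.), CH2Cl2, 0 °C
Reagents that add atoms: diethyl chlorophosphate, CCOP(=O)(Cl)OCC
Why: Phosphorylation gives a primary allylic phosphate, a leaving group that tolerates alkoxide base and is a standard electrophile for organocopper species.

Step 19
Reactants: 29 allylic phosphate
Product: 30 2-{(Z)-[5,5-dimethyl-3,4,5,6,7,8-hexahydronaphthalen-2(1H)-ylidene]methyl}-4,4,5,5-tetramethyl-1,3,2-dioxaborolane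
Conditions: CuCl (10 mol %), Xantphos (10 mol %), B2pin2, KOt-Bu, THF, rt
Reagents that add atoms: bis(pinacolato)diboron, CC1(C)OB(OC1(C)C)B1OC(C)(C)C(C)(C)O1
Why: Copper-catalysed borylative cyclisation (intramolecular alkyne carboboration): syn-borylcupration puts boron on the terminal carbon and monovalent copper on C2', and the alkenylcopper displaces the primary phosphate at C1' (6-exo) with retention, so boron ends cis to C1' and the Z geometry is fixed; direct allylic borylation is disfavoured because its SN2' carbon is fully substituted.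

Step 20
Reactants: 30 alkenylboronate
Product: 32 (2Z)-2-(iodomethylidene)-5,5-dimethyl-1,2,3,4,5,6,7,8-octahydronaphthalene, via methoxyborate 31 (not isolated)
Conditions: NaOMe, MeOH/THF, −78 °C; then I2, −78 to 0 °C
Reagents that add atoms: iodine, II
Why: Iododeboronation of the preformed borate complex with iodine proceeds with retention of alkene geometry when base is added before the halogen, and at low temperature the tetrasubstituted ring alkene does not add iodine.

Step 21
Reactants: 19 methyl (2S)-2-[(3R,6R)-6-(2-iodoethyl)-6-methyl-1,2-dioxan-3-yl]propanoate; 32 (2Z)-alkenyl iodide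
Product: 34 methyl (2S)-2-[(3R,6S)-6-{(3Z)-3-[5,5-dimethyl-3,4,5,6,7,8-hexahydronaphthalen-2(1H)-ylidene]propyl}-6-methyl-1,2-dioxan-3-yl]propanoate, via alkylzinc iodide 33 (not isolated)
Conditions: 19, Zn dust, LiCl, THF, 30 °C; then 32, PdCl2(dppf) (5 mol %), THF, rt
Reagents that add atoms: none
Why: Negishi coupling: zinc inserts into the primary C–I bond, the alkylzinc iodide should tolerate the ester and the dialkyl peroxide, and coupling at zerovalent palladium with the alkenyl iodide forms C8–C9 with retention of the Z geometry under base-free conditions.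

Step 22
Reactants: 34 coupled methyl ester
Product: 35 (2S)-2-[(3R,6S)-6-{(3Z)-3-[5,5-dimethyl-3,4,5,6,7,8-hexahydronaphthalen-2(1H)-ylidene]propyl}-6-methyl-1,2-dioxan-3-yl]propanoic acid
Conditions: LiOH, THF/H2O, 0 °C; then 1 M HCl to pH 3
Reagents that add atoms: lithium hydroxide, [Li+].[OH-]
Why: Saponification of the methyl ester at low temperature, mild enough to leave the 1,2-dioxane, the C2 centre and the skipped diene intact.

**Compound list**

1 | geraniol | CC(C)=CCC/C(C)=C/CO | starting material
2 | (2R,3R)-2,3-epoxygeraniol | OC[C@H]1O[C@]1(C)CCC=C(C)C | intermediate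
3 | (3R)-3,7-dimethyloct-6-ene-1,3-diol | OCC[C@](C)(O)CCC=C(C)C | intermediate
4 | (3R)-3,7-dimethyl-1-(triisopropylsilyloxy)oct-6-en-3-ol | CC(C)[Si](OCC[C@](C)(O)CCC=C(C)C)(C(C)C)C(C)C | intermediate
5 | (3R)-3,7-dimethyl-3-(triethylsilyloxy)-1-(triisopropylsilyloxy)oct-6-ene | CC(C)[Si](OCC[C@](C)(O[Si](CC)(CC)CC)CCC=C(C)C)(C(C)C)C(C)C | intermediate
6 | ozonide of 5 (1,2,4-trioxolane, not isolated) | CC1(C)OOC(CC[C@@](C)(O[Si](CC)(CC)CC)CCO[Si](C(C)C)(C(C)C)C(C)C)O1 | intermediate
7 | (4R)-4-methyl-4-(triethylsilyloxy)-6-(triisopropylsilyloxy)hexanal | O=CCC[C@@](C)(O[Si](CC)(CC)CC)CCO[Si](C(C)C)(C(C)C)C(C)C | intermediate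
8 | (4S)-4-benzyl-3-propanoyl-1,3-oxazolidin-2-one | CCC(=O)N1[C@@H](Cc2ccccc2)COC1=O | starting material
9 | dibutylboron Z-enolate of 8 (not isolated) | C/C=C(\OB(CCCC)CCCC)N1[C@@H](Cc2ccccc2)COC1=O | intermediate
10 | (4S)-4-benzyl-3-[(2S,3R,6R)-3-hydroxy-2,6-dimethyl-6-(triethylsilyloxy)-8-(triisopropylsilyloxy)octanoyl]-1,3-oxazolidin-2-one | C[C@H](C(=O)N1[C@@H](Cc2ccccc2)COC1=O)[C@H](O)CC[C@@](C)(O[Si](CC)(CC)CC)CCO[Si](C(C)C)(C(C)C)C(C)C | intermediate
11 | (2S,3R,6R)-3-hydroxy-2,6-dimethyl-6-(triethylsilyloxy)-8-(triisopropylsilyloxy)octanoic acid (formed as its lithium salt, not isolated) | C[C@H](C(=O)O)[C@H](O)CC[C@@](C)(O[Si](CC)(CC)CC)CCO[Si](C(C)C)(C(C)C)C(C)C | intermediate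
12 | (2S,3R,6R)-3,6-dihydroxy-2,6-dimethyl-8-(triisopropylsilyloxy)octanoic acid | C[C@H](C(=O)O)[C@H](O)CC[C@@](C)(O)CCO[Si](C(C)C)(C(C)C)C(C)C | intermediate
13 | tripotassium salt of 12 (carboxylate and both alkoxides, not isolated) | C[C@H](C(=O)[O-])[C@H]([O-])CC[C@@](C)([O-])CCO[Si](C(C)C)(C(C)C)C(C)C.[K+].[K+].[K+] | intermediate
14 | (2S,3R,6R)-3,6-bis(aminooxy)-2,6-dimethyl-8-(triisopropylsilyloxy)octanoic acid | C[C@H](C(=O)O)[C@H](ON)CC[C@@](C)(ON)CCO[Si](C(C)C)(C(C)C)C(C)C | intermediate
15 | methyl (2S,3R,6R)-3,6-bis(aminooxy)-2,6-dimethyl-8-(triisopropylsilyloxy)octanoate | C[C@H](C(=O)OC)[C@H](ON)CC[C@@](C)(ON)CCO[Si](C(C)C)(C(C)C)C(C)C | intermediate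
16 | eight-membered cyclic cis-hyponitrite (ring O–N=N–O–C6–C5–C4–C3, centres as in 15, not isolated) | C[C@H](C(=O)OC)[C@H]1CC[C@](C)(CCO[Si](C(C)C)(C(C)C)C(C)C)O/N=N\O1 | intermediate
17 | methyl (2S)-2-[(3R,6R)-6-methyl-6-[2-(triisopropylsilyloxy)ethyl]-1,2-dioxan-3-yl]propanoate | C[C@H](C(=O)OC)[C@H]1CC[C@](C)(CCO[Si](C(C)C)(C(C)C)C(C)C)OO1 | intermediate
18 | methyl (2S)-2-[(3R,6R)-6-(2-hydroxyethyl)-6-methyl-1,2-dioxan-3-yl]propanoate | C[C@H](C(=O)OC)[C@H]1CC[C@](C)(CCO)OO1 | intermediate
19 | methyl (2S)-2-[(3R,6R)-6-(2-iodoethyl)-6-methyl-1,2-dioxan-3-yl]propanoate | C[C@H](C(=O)OC)[C@H]1CC[C@](C)(CCI)OO1 | intermediate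
20 | 2,2-dimethylcyclohexanone | CC1(C)CCCCC1=O | starting material
21 | methyl 3,3-dimethyl-2-oxocyclohexane-1-carboxylate (racemic, enolisable) | COC(=O)C1CCCC(C)(C)C1=O | intermediate
22 | sodium enolate of 21 (not isolated) | COC(=O)C1=C([O-])C(C)(C)CCC1.[Na+] | intermediate
23 | methyl 3,3-dimethyl-2-(trifluoromethylsulfonyloxy)cyclohex-1-ene-1-carboxylate | COC(=O)C1=C(OS(=O)(=O)C(F)(F)F)C(C)(C)CCC1 | intermediate
24 | (4-bromobut-1-yn-1-yl)trimethylsilane | C[Si](C)(C)C#CCCBr | starting material
25 | [4-(trimethylsilyl)but-3-yn-1-yl]zinc bromide (not isolated) | C[Si](C)(C)C#CCC[Zn]Br | intermediate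
26 | methyl 3,3-dimethyl-2-[4-(trimethylsilyl)but-3-yn-1-yl]cyclohex-1-ene-1-carboxylate | COC(=O)C1=C(CCC#C[Si](C)(C)C)C(C)(C)CCC1 | intermediate
27 | {3,3-dimethyl-2-[4-(trimethylsilyl)but-3-yn-1-yl]cyclohex-1-en-1-yl}methanol | OCC1=C(CCC#C[Si](C)(C)C)C(C)(C)CCC1 | intermediate
28 | [2-(but-3-yn-1-yl)-3,3-dimethylcyclohex-1-en-1-yl]methanol | OCC1=C(CCC#C)C(C)(C)CCC1 | intermediate
29 | [2-(but-3-yn-1-yl)-3,3-dimethylcyclohex-1-en-1-yl]methyl diethyl phosphate | CCOP(=O)(OCC)OCC1=C(CCC#C)C(C)(C)CCC1 | intermediate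
30 | 2-{(Z)-[5,5-dimethyl-3,4,5,6,7,8-hexahydronaphthalen-2(1H)-ylidene]methyl}-4,4,5,5-tetramethyl-1,3,2-dioxaborolane (boron cis to C1') | CC1(C)OB(OC1(C)C)/C=C1/CCC2=C(CCCC2(C)C)C1 | intermediate
31 | sodium methoxyborate of 30 (not isolated) | CO[B-]1(OC(C)(C)C(C)(C)O1)/C=C1/CCC2=C(CCCC2(C)C)C1.[Na+] | intermediate
32 | (2Z)-2-(iodomethylidene)-5,5-dimethyl-1,2,3,4,5,6,7,8-octahydronaphthalene (iodine cis to C1') | I/C=C1/CCC2=C(CCCC2(C)C)C1 | intermediate
33 | alkylzinc iodide from 19 (C8–ZnI, not isolated) | C[C@H](C(=O)OC)[C@H]1CC[C@](C)(CC[Zn]I)OO1 | intermediate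
34 | methyl (2S)-2-[(3R,6S)-6-{(3Z)-3-[5,5-dimethyl-3,4,5,6,7,8-hexahydronaphthalen-2(1H)-ylidene]propyl}-6-methyl-1,2-dioxan-3-yl]propanoate | C[C@H](C(=O)OC)[C@H]1CC[C@](C)(CC/C=C2/CCC3=C(CCCC3(C)C)C2)OO1 | intermediate
35 | (2S)-2-[(3R,6S)-6-{(3Z)-3-[5,5-dimethyl-3,4,5,6,7,8-hexahydronaphthalen-2(1H)-ylidene]propyl}-6-methyl-1,2-dioxan-3-yl]propanoic acid | C[C@H](C(=O)O)[C@H]1CC[C@](C)(CC/C=C2/CCC3=C(CCCC3(C)C)C2)OO1 | target

**Count and risks**

Total step count: 22. Longest linear sequence: 14 steps (steps 1–12, 21 and 22); the bicyclic branch is steps 13–20.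

Steps most likely to fail:

1. Step 10 (proposed new method). The nitrogen centres may couple between molecules instead of within one, or the alkoxynitrene equivalent at the secondary C3 oxygen may rearrange. After loss of N2, hydrogen transfer from C3–H to the C6 oxygen radical, or β-scission at C6, may outrun O–O recombination. The fallback forms the two C–O bonds instead of the O–O bond, by known reactions; it sets out from geraniol 1 and rejoins the route at alcohol 18. Sharpless epoxidation with L-(+)-diethyl tartrate gives (2S,3S)-2,3-epoxygeraniol F1, and opening with NaAlH2(OCH2CH2OMe)2 gives (3S)-3,7-dimethyloct-6-ene-1,3-diol F2. Tosylation of the primary hydroxyl gives (3S)-3-hydroxy-3,7-dimethyloct-6-en-1-yl 4-methylbenzenesulfonate F3, and KOt-Bu closes (2S)-2-methyl-2-(4-methylpent-3-en-1-yl)oxetane F4 with the tertiary C–O bond intact. Ozonolysis, through the ozonide of the oxetane F5, gives 3-[(2S)-2-methyloxetan-2-yl]propanal F6, and Wittig olefination with methyl 2-(triphenylphosphoranylidene)propanoate gives methyl (2E)-2-methyl-5-[(2S)-2-methyloxetan-2-yl]pent-2-enoate F7. Opening of the oxetane by H2O2 with Me3SiOTf, at the tertiary carbon with inversion, gives methyl (2E,6R)-6-hydroperoxy-8-hydroxy-2,6-dimethyloct-2-enoate F8, which has the target configuration at C6. Intramolecular peroxy-Michael addition (Et2NH, CF3CH2OH; 6-exo) then closes the 1,2-dioxane. C2 and C3 are set without reagent control in this closure, so the diastereomers must be separated; the required one is 18.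

2. Step 19. The copper–boryl species may react directly with the allylic phosphate, or the alkenylcopper may be protonated before the slower six-membered ring closure, giving uncyclised alkenylboronate. The fallback separates the two events: the C1'–C2' bond is made intermolecularly and ring B is closed at C4'–C4a' instead. It sets out from enol triflate 23 and rejoins at 30. Reduction with i-Bu2AlH gives [3,3-dimethyl-2-(trifluoromethylsulfonyloxy)cyclohex-1-en-1-yl]methanol F9, and phosphorylation gives its diethyl phosphate F10. Copper-catalysed three-component boryl-allylation of 4-chlorobut-1-yne with B2pin2 and F10 (CuCl, Xantphos, KOt-Bu) gives the (E)-4-chlorobut-1-enylboronate bearing the ring CH2 on C2 cis to boron F11. NaI in acetone gives the corresponding iodide F12, and zinc insertion gives the alkylzinc iodide F13. Intramolecular Negishi coupling with the enol triflate (PdCl2(dppf)) closes ring B to 30; the pinacol boronate is inert under these base-free conditions.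

3. Step 21. Zinc metal may reduce the O–O bond during insertion, the low-valent palladium–phosphine system may attack the peroxide, or the organozinc may be protonated. The fallback reverses the polarity of the coupling so that the peroxide never meets zinc metal; it sets out from alkenyl iodide 32 and rejoins at 34. Iodine–lithium exchange (t-BuLi, Et2O, −78 °C) gives the (Z)-alkenyllithium F14, and ZnCl2 gives the (Z)-alkenylzinc chloride F15. This is coupled with alkyl iodide 19 under conditions for unactivated alkyl electrophiles (Pd2(dba)3, tricyclopentylphosphine, N-methylimidazole, THF/NMP).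

**Further compounds**

F1 | step 10 | (2S,3S)-2,3-epoxygeraniol | OC[C@@H]1O[C@@]1(C)CCC=C(C)C
F2 | step 10 | (3S)-3,7-dimethyloct-6-ene-1,3-diol | OCC[C@@](C)(O)CCC=C(C)C
F3 | step 10 | (3S)-3-hydroxy-3,7-dimethyloct-6-en-1-yl 4-methylbenzenesulfonate | Cc1ccc(cc1)S(=O)(=O)OCC[C@@](C)(O)CCC=C(C)C
F4 | step 10 | (2S)-2-methyl-2-(4-methylpent-3-en-1-yl)oxetane | C[C@]1(CCC=C(C)C)CCO1
F5 | step 10 | ozonide of F4 (3,3-dimethyl-5-{2-[(2S)-2-methyloxetan-2-yl]ethyl}-1,2,4-trioxolane) | CC1(C)OOC(CC[C@@]2(C)CCO2)O1
F6 | step 10 | 3-[(2S)-2-methyloxetan-2-yl]propanal | O=CCC[C@@]1(C)CCO1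
F7 | step 10 | methyl (2E)-2-methyl-5-[(2S)-2-methyloxetan-2-yl]pent-2-enoate | COC(=O)/C(C)=C/CC[C@@]1(C)CCO1
F8 | step 10 | methyl (2E,6R)-6-hydroperoxy-8-hydroxy-2,6-dimethyloct-2-enoate | COC(=O)/C(C)=C/CC[C@@](C)(OO)CCO
F9 | step 19 | [3,3-dimethyl-2-(trifluoromethylsulfonyloxy)cyclohex-1-en-1-yl]methanol | OCC1=C(OS(=O)(=O)C(F)(F)F)C(C)(C)CCC1
F10 | step 19 | [3,3-dimethyl-2-(trifluoromethylsulfonyloxy)cyclohex-1-en-1-yl]methyl diethyl phosphate | CCOP(=O)(OCC)OCC1=C(OS(=O)(=O)C(F)(F)F)C(C)(C)CCC1
F11 | step 19 | 2-[(1E)-4-chloro-2-{[3,3-dimethyl-2-(trifluoromethylsulfonyloxy)cyclohex-1-en-1-yl]methyl}but-1-en-1-yl]-4,4,5,5-tetramethyl-1,3,2-dioxaborolane | ClCC/C(CC1=C(OS(=O)(=O)C(F)(F)F)C(C)(C)CCC1)=C/B1OC(C)(C)C(C)(C)O1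
F12 | step 19 | 2-[(1E)-4-iodo-2-{[3,3-dimethyl-2-(trifluoromethylsulfonyloxy)cyclohex-1-en-1-yl]methyl}but-1-en-1-yl]-4,4,5,5-tetramethyl-1,3,2-dioxaborolane | ICC/C(CC1=C(OS(=O)(=O)C(F)(F)F)C(C)(C)CCC1)=C/B1OC(C)(C)C(C)(C)O1
F13 | step 19 | alkylzinc iodide from F12 (C4'–ZnI) | I[Zn]CC/C(CC1=C(OS(=O)(=O)C(F)(F)F)C(C)(C)CCC1)=C/B1OC(C)(C)C(C)(C)O1
F14 | step 21 | (Z)-[5,5-dimethyl-3,4,5,6,7,8-hexahydronaphthalen-2(1H)-ylidene]methyllithium | [Li]/C=C1/CCC2=C(CCCC2(C)C)C1
F15 | step 21 | (Z)-[5,5-dimethyl-3,4,5,6,7,8-hexahydronaphthalen-2(1H)-ylidene]methylzinc chloride | Cl[Zn]/C=C1/CCC2=C(CCCC2(C)C)C1
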